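## Structural features

Paratocarpin B is a chalcone: two benzene rings joined by a three-carbon (E)-enone, ring A on the carbonyl side and ring B on the alkene side. Ring A has a free hydroxyl on C2' and is fused across C3'–C4' to a 2,2-dimethyl-2H-pyran whose oxygen sits on C4' (a 5-hydroxy-2,2-dimethyl-2H-chromen-6-yl ketone). Ring B has a hydroxyl on C4 and a 3-methylbut-2-enyl (prenyl) chain on C3. There is no stereogenic centre, so no centres stand next to each other; the only stereochemical element is the E geometry of the Cα=Cβ bond. The fragile groups are the 2'-hydroxy enone (base closes it to a flavanone, nucleophiles add to it), the prenyl and chromene alkenes (acid adds the neighbouring phenol across them) and the free phenols (oxidation). The real difficulty is regiochemical: ring A is 1,2,3,4-tetrasubstituted, and electrophilic prenylation of a resorcinol ketone between its two oxygens competes with attack at C5' and at oxygen. In addition the pyran must close through O4' and not O2', and the two ortho-prenylphenol units must be told apart, because one is cyclized oxidatively and the other is kept. The key step uses the sequence around ring A (acyl on C1', oxygen on C2', carbon on C3', oxygen on C4', hydrogen on C5' and C6'), which is what a 1,3-dioxygenated butadiene with a C2 substituent gives with a terminal ynone when the C1'–C2' and C5'–C6' bonds are formed.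

## Logic of the disconnections

18 to 17. The O–Si bond on the ring B oxygen is restored. Ring B holds the same ortho-prenylphenol motif as ring A, so it must be masked while ring A is oxidized. There is no skeletal gain, but the two prenyl groups become distinguishable. The forward step must free the phenol without base strong enough to close the 2'-hydroxy enone to a flavanone and without acid; buffered fluoride meets this.

17 to 15 (through 16). The O4'–CMe2 bond of the pyran is cut and the C3=C4 unsaturation is removed, leaving an open prenyl chain on C3'. This turns the chromene problem into the substitution pattern of ring A and makes both halves carry the same side chain. The forward oxidation must act on the ring A prenyl group only and must close through O4'. The free 4'-hydroxyl (against a silyl ether on ring B) and the hydrogen bond that ties O2' to the ketone are relied on for both.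

15 to 9 and 13 (through 14). The C1'–C2' and C5'–C6' bonds of ring A are cut, with methanol and two silyl groups added back. The atom map is: diene C1 (ketene acetal) becomes C2', C2 (prenyl) becomes C3', C3 becomes C4', C4 (CH2) becomes C5'; the terminal alkyne carbon becomes C6' and the internal one C1'. This map fits 9, 13 and 15 as they stand in the compound list. Ring A disappears and two acyclic fragments of similar size remain, so the route is convergent and no resorcinol has to be alkylated. The forward step needs the right orientation, reaction at the alkyne and not at the enone alkene of 9, aromatization by loss of methanol, and survival of the ring B silyl ether in the acid that strips the two trimethylsilyl groups.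

9 to 6 and 7 (through 8). The C(=O)–C(sp) bond is cut. The reactive cross-conjugated ynone 9 is traced to the stable amide 6 and the commercial nucleophile 7, with no oxidation-state adjustment. The forward step requires that the tetrahedral adduct 8 hold until the quench and that the quench be acidic, so that the amine set free cannot add to the ynone.

6 to 4 and 5. The Cα=Cβ double bond is cut. One olefination brings in two carbons and the acyl-transfer group together. The forward step must be E-selective and must use a base that leaves the aryl silyl ether alone.

4 to 3, then 3 to 1 and 2. The O–Si bond and the aryl C3–CH2 bond are cut. The para position of 1 is blocked, so only the ortho carbon and the oxygen compete; the forward step must favour carbon.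

13 to 12 to 11, then 11 to 10 and 2. Two O–Si bonds are cut, then the C2–CH2 bond. The prenyl group destined for C3' is placed on the central carbon of a 1,3-dicarbonyl compound, where C-alkylation is reliable. The forward steps need monoalkylation, then silylation at the ketone oxygen, then deprotonation at the terminal methyl group and not at the prenyl CH2, and exclusion of moisture from 13.

## Other disconnections considered

Alternative 1: The pyran ring and its fusion to ring A are taken apart together. In chromene numbering the aryl C8a–O1 bond, the aryl C4a–C4 bond and the O1–C2 bond are cut, which leads from 5-(methoxymethoxy)-2,2-dimethyl-2H-chromene A1 back to 3-(methoxymethoxy)-2-(trimethylsilyl)phenyl trifluoromethanesulfonate A2 and 3-methylbut-2-enal A3. In the forward key step CsF would trigger 1,2-elimination of A2 to a 3-alkoxy aryne. The carbonyl oxygen of A3 should add to the aryne carbon remote from the acetal oxygen, the aryl anion should close onto the carbonyl carbon, and the benzoxete so formed should open to an ortho-quinone methide that electrocyclizes to A1. In its favour, no resorcinol is prenylated and no oxidant is used. The position of the pyran oxygen in A1 follows from the inductive bias of the alkoxy aryne, so the choice between two phenol oxygens never arises. On this point it is better than the chosen plan, which depends on a hydrogen bond in step 9. Against it here, A1 is only the bicyclic core. The enone and ring B would still have to be attached at C6 of A1 by directed lithiation and acylation with an amide such as 6, and the ring oxygen can direct to C8 in competition. The acetal must finally be removed with acid next to the chromene and prenyl alkenes, A2 needs several steps from a resorcinol derivative, and a second aryne can intercept the quinone methide. In comparison, the alternative starts from an existing benzene ring and builds the pyran, whereas the chosen plan builds the benzene ring and closes the pyran afterwards. Mechanistically both are polarity-controlled unions of two π systems with sound precedent for the reaction type, so they are equal there. In step count the alternative is expected to be equal or slightly longer, and it carries two protecting groups into the last intermediate against one.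

Alternative 2: Both bonds of the ketone carbon are cut, the bond from the carbonyl carbon to ring A and the bond from the carbonyl carbon to Cα. This gives 6-iodo-5-(methoxymethoxy)-2,2-dimethyl-2H-chromene A4, carbon monoxide A5 and (E)-2-{2-[4-(tert-butyldimethylsilyloxy)-3-(3-methylbut-2-enyl)phenyl]ethenyl}-4,4,5,5-tetramethyl-1,3,2-dioxaborolane A6. Their union is the doubly protected chalcone (E)-3-[4-(tert-butyldimethylsilyloxy)-3-(3-methylbut-2-enyl)phenyl]-1-[5-(methoxymethoxy)-2,2-dimethyl-2H-chromen-6-yl]prop-2-en-1-one A7, the methoxymethyl tert-butyldimethylsilyl diether of paratocarpin B. In the forward key step A4 would add oxidatively to zerovalent palladium formed from PdCl2(dppf), A5 would insert, A6 would transmetalate under K2CO3, and reductive elimination should give A7 with the alkene geometry retained. In its favour, two complete halves are joined at the carbonyl in the last skeletal step, the enone of A7 forms under nearly neutral conditions, and neither a terminal ynone nor a silyloxy diene is handled. On convergence and on stability of the intermediates it is the better plan. Against it here, direct coupling without uptake of A5 competes when insertion is slow, and A4 is electron-rich with an ortho alkoxy group. Alkenylboron partners are less usual in this reaction than arylboron partners. A4 presupposes a chromene synthesis (for instance A1, then lithiation and iodination), A6 needs about three steps from 4, a toxic gas is used, and A7 still carries two protecting groups, one of which needs acid. In comparison, the ring A regiochemistry is not solved by the coupling but only moved into the synthesis of A4, whereas the chosen plan solves it in the key step. Mechanistically the coupling is a well-understood catalytic cycle, equal in reliability of type to the cycloaddition. The alternative is expected to be longer overall, although its longest linear sequence could be equal.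

Alternative 3: Only the pyran O–CMe2 bond is cut, on a chalcone whose ring B oxygen is an acetal. The cut leads from (E)-1-(5-hydroxy-2,2-dimethyl-2H-chromen-6-yl)-3-[4-(methoxymethoxy)-3-(3-methylbut-2-enyl)phenyl]prop-2-en-1-one A9, the ring B methoxymethyl ether of paratocarpin B, back to the open diprenylchalcone (E)-1-[2,4-dihydroxy-3-(3-methylbut-2-enyl)phenyl]-3-[4-(methoxymethoxy)-3-(3-methylbut-2-enyl)phenyl]prop-2-en-1-one A8. In the forward key step DDQ would abstract hydride from the benzylic CH2 of the ring A prenyl group of A8, and the ortho-quinone methide would close through the ring A oxygen para to the ketone to give A9. In its favour, A8 would come from a Claisen–Schmidt condensation of a ring A methyl ketone with a ring B aldehyde, all classical operations with no moisture-sensitive diene and no ynone. In step count and simplicity of operation it is better than the chosen plan. The key step that turns A8 into A9 is the same reaction as step 9 of the chosen plan, with the same selectivity questions, so the two are equal there. Against it here, the ring A ketone needs a prenyl group placed between the two hydroxyls of a 2,4-dihydroxyaryl ketone by electrophilic alkylation, where the other free ring position next to a hydroxyl and the oxygens compete. The chosen plan removes this problem by bringing the prenyl group in on the diene. The acetal of A9 must also be removed with acid at the very end, where the chosen plan uses buffered fluoride. In comparison, the alternative is shorter and simpler, while the chosen plan offers regiocontrol of ring A and a milder last step.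

Key step: step 8

Remark: 12 and 13 are taken as mixtures of double-bond isomers, which does not matter because neither geometry is carried into the arene; salts formed by simple deprotonation inside a step are treated as the reacting form of the numbered compound.

## Steps

Step 1
Reactants: 1 4-hydroxybenzaldehyde; 2 1-bromo-3-methylbut-2-ene
Product: 3 4-hydroxy-3-(3-methylbut-2-enyl)benzaldehyde
Conditions: aq KOH (10%), rt
Reagents that add atoms: none
Why: Ortho C-alkylation of an ambident phenoxide: in water the oxygen is hydrogen-bonded and the allylic bromide is taken up at the ring carbon ortho to the oxygen, the para position being blocked; the O-prenyl ether and unreacted 1 are expected as separable by-products.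

Step 2
Reactants: 3 4-hydroxy-3-(3-methylbut-2-enyl)benzaldehyde
Product: 4 4-(tert-butyldimethylsilyloxy)-3-(3-methylbut-2-enyl)benzaldehyde
Conditions: t-BuMe2SiCl, imidazole, DMF, rt
Reagents that add atoms: tert-butyldimethylsilyl chloride, CC(C)(C)[Si](C)(C)Cl
Why: Standard silylation of a phenol; the silyl ether protects the ring B oxygen from the Grignard reagent, from the acid work-up of step 8 and from DDQ.

Step 3
Reactants: 4 4-(tert-butyldimethylsilyloxy)-3-(3-methylbut-2-enyl)benzaldehyde; 5 diethyl {2-[methoxy(methyl)amino]-2-oxoethyl}phosphonate
Product: 6 (E)-3-[4-(tert-butyldimethylsilyloxy)-3-(3-methylbut-2-enyl)phenyl]-N-methoxy-N-methylprop-2-enamide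
Conditions: NaH, THF, 0 °C → rt
Reagents that add atoms: none
Why: Horner–Wadsworth–Emmons olefination with a stabilized phosphonoacetamide anion, whose reversible addition leads to the E alkene; the product already carries the acyl-transfer group for step 4.

Step 4
Reactants: 6 (E)-3-[4-(tert-butyldimethylsilyloxy)-3-(3-methylbut-2-enyl)phenyl]-N-methoxy-N-methylprop-2-enamide; 7 ethynylmagnesium bromide
Product: 9 (E)-1-[4-(tert-butyldimethylsilyloxy)-3-(3-methylbut-2-enyl)phenyl]pent-1-en-4-yn-3-one, via magnesium hemiaminal chelate 8 (not isolated)
Conditions: 7 (2.5 equiv), THF, 0 °C → rt; poured into cold 1 M aq HCl/Et2O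
Reagents that add atoms: none
Why: Acyl substitution of a Weinreb amide by an alkynyl Grignard reagent: chelate 8 does not collapse before the quench, so the ynone never meets the nucleophile, and the cold acid protonates the released amine before it can add to the ynone.

Step 5
Reactants: 10 methyl acetoacetate; 2 1-bromo-3-methylbut-2-ene
Product: 11 methyl 2-acetyl-5-methylhex-4-enoate (racemic)
Conditions: NaH, THF, 0 °C; then 2, 0 °C → rt (10 in slight excess)
Reagents that add atoms: none
Why: Acetoacetic ester alkylation: C-alkylation of a β-keto ester enolate by an allylic bromide; the slight excess of 10 suppresses dialkylation.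

Step 6
Reactants: 11 methyl 2-acetyl-5-methylhex-4-enoate
Product: 12 methyl 2-(3-methylbut-2-enyl)-3-(trimethylsilyloxy)but-2-enoate (E/Z mixture)
Conditions: Me3SiCl, Et3N, toluene, rt
Reagents that add atoms: chlorotrimethylsilane, C[Si](C)(C)Cl
Why: O-Silylation of the enol form of a β-keto ester, the usual first stage in making 1-alkoxy-1,3-bis(silyloxy)butadienes.

Step 7
Reactants: 12 methyl 2-(3-methylbut-2-enyl)-3-(trimethylsilyloxy)but-2-enoate
Product: 13 1-methoxy-2-(3-methylbut-2-enyl)-1,3-bis(trimethylsilyloxy)buta-1,3-diene
Conditions: LiN(i-Pr)2, THF, −78 °C; Me3SiCl, −78 °C → rt; non-aqueous work-up (pentane, filtration)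
Reagents that add atoms: chlorotrimethylsilane, C[Si](C)(C)Cl
Why: Kinetic deprotonation of the γ-methyl group of the vinylogous ester and O-silylation at the ester oxygen, the usual second stage of the diene preparation; the prenyl CH2 is far less acidic because its anion is not conjugated with the ester.

Step 8
Reactants: 9 (E)-1-[4-(tert-butyldimethylsilyloxy)-3-(3-methylbut-2-enyl)phenyl]pent-1-en-4-yn-3-one; 13 1-methoxy-2-(3-methylbut-2-enyl)-1,3-bis(trimethylsilyloxy)buta-1,3-diene
Product: 15 (E)-3-[4-(tert-butyldimethylsilyloxy)-3-(3-methylbut-2-enyl)phenyl]-1-[2,4-dihydroxy-3-(3-methylbut-2-enyl)phenyl]prop-2-en-1-one, via cyclohexadiene cycloadduct 14 (not isolated)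
Conditions: 13 (1.5 equiv), toluene, 0 °C → 45 °C; then 1 M aq HCl, THF, 0 °C
Reagents that add atoms: none
Why: A normal-electron-demand Diels–Alder reaction in which both bonds form in one asynchronous event: the CH2 terminus of 13, which has the largest HOMO coefficient, attacks the terminal alkyne carbon of 9 (the β-carbon of the ynone) and the ketene acetal carbon joins the internal, acyl-bearing alkyne carbon. Ring A is closed by this intermolecular [4+2] cycloaddition as the cyclohexa-1,4-diene 14. The closest known reaction type is the cycloaddition of 1-alkoxy-1,3-bis(silyloxy)butadienes with acetylenic ketones and esters, followed by aromatization to 2,4-dihydroxyaryl carbonyl compounds. Cold dilute acid hydrolyses the silyl enol ether and the mixed silyl methyl ketal of 14; methanol is lost from the ketal carbon and tautomerization gives the arene, driven by aromaticity. The only stereocentre formed, the ketal carbon of 14, is destroyed in the aromatization, so nothing has to be controlled. The orientation is secured because the oxygen on diene C1 directs the acyl group ortho and the oxygen on C3 directs it para, and both point the same way. The alkyne should react in preference to the enone alkene because it is terminal, unhindered and the more electron-poor π bond, whereas the alkene is 1,2-disubstituted and receives electron density from the silyloxyaryl ring. The aryl tert-butyldimethylsilyl ether and both prenyl groups should survive the brief cold acid treatment that removes the trimethylsilyl groups.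

Step 9
Reactants: 15 (E)-3-[4-(tert-butyldimethylsilyloxy)-3-(3-methylbut-2-enyl)phenyl]-1-[2,4-dihydroxy-3-(3-methylbut-2-enyl)phenyl]prop-2-en-1-one
Product: 17 (E)-3-[4-(tert-butyldimethylsilyloxy)-3-(3-methylbut-2-enyl)phenyl]-1-(5-hydroxy-2,2-dimethyl-2H-chromen-6-yl)prop-2-en-1-one, via ortho-quinone methide 16 (not isolated)
Conditions: DDQ (1.1 equiv), benzene, rt → 60 °C
Reagents that add atoms: none
Why: Oxidative cyclization of an ortho-prenylphenol with DDQ: hydride abstraction from the benzylic, allylic CH2 of the 3'-prenyl group gives 16, which closes by oxa-6π electrocyclization through O4'. O2' is held in a hydrogen bond to the ketone and stays free, and the ring B prenyl group, next to a silyl ether, cannot form a quinone methide.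

Step 10
Reactants: 17 (E)-3-[4-(tert-butyldimethylsilyloxy)-3-(3-methylbut-2-enyl)phenyl]-1-(5-hydroxy-2,2-dimethyl-2H-chromen-6-yl)prop-2-en-1-one
Product: 18 paratocarpin B, (E)-1-(5-hydroxy-2,2-dimethyl-2H-chromen-6-yl)-3-[4-hydroxy-3-(3-methylbut-2-enyl)phenyl]prop-2-en-1-one
Conditions: Bu4NF, AcOH (1:1), THF, 0 °C
Reagents that add atoms: none
Why: Fluoride cleavage of an aryl silyl ether; acetic acid buffers the phenoxide that is released, so the 2'-hydroxy enone should not close to the flavanone and the E alkene, the prenyl group and the chromene are untouched.

## Compound list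

1 | 4-hydroxybenzaldehyde | O=Cc1ccc(O)cc1 | starting material
2 | 1-bromo-3-methylbut-2-ene | CC(C)=CCBr | starting material
3 | 4-hydroxy-3-(3-methylbut-2-enyl)benzaldehyde | CC(C)=CCc1cc(C=O)ccc1O | intermediate
4 | 4-(tert-butyldimethylsilyloxy)-3-(3-methylbut-2-enyl)benzaldehyde | CC(C)=CCc1cc(C=O)ccc1O[Si](C)(C)C(C)(C)C | intermediate
5 | diethyl {2-[methoxy(methyl)amino]-2-oxoethyl}phosphonate | CCOP(=O)(OCC)CC(=O)N(C)OC | starting material
6 | (E)-3-[4-(tert-butyldimethylsilyloxy)-3-(3-methylbut-2-enyl)phenyl]-N-methoxy-N-methylprop-2-enamide | CON(C)C(=O)/C=C/c1ccc(O[Si](C)(C)C(C)(C)C)c(CC=C(C)C)c1 | intermediate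
7 | ethynylmagnesium bromide | C#C[Mg]Br | starting material
8 | bromomagnesium (E)-1-[4-(tert-butyldimethylsilyloxy)-3-(3-methylbut-2-enyl)phenyl]-3-[methoxy(methyl)amino]pent-1-en-4-yn-3-olate (racemic tetrahedral adduct) | C#CC(O[Mg]Br)(N(C)OC)/C=C/c1ccc(O[Si](C)(C)C(C)(C)C)c(CC=C(C)C)c1 | intermediate (not isolated)
9 | (E)-1-[4-(tert-butyldimethylsilyloxy)-3-(3-methylbut-2-enyl)phenyl]pent-1-en-4-yn-3-one | C#CC(=O)/C=C/c1ccc(O[Si](C)(C)C(C)(C)C)c(CC=C(C)C)c1 | intermediate
10 | methyl acetoacetate | COC(=O)CC(C)=O | starting material
11 | methyl 2-acetyl-5-methylhex-4-enoate (racemic) | COC(=O)C(CC=C(C)C)C(C)=O | intermediate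
12 | methyl 2-(3-methylbut-2-enyl)-3-(trimethylsilyloxy)but-2-enoate (E/Z mixture) | COC(=O)C(CC=C(C)C)=C(C)O[Si](C)(C)C | intermediate
13 | 1-methoxy-2-(3-methylbut-2-enyl)-1,3-bis(trimethylsilyloxy)buta-1,3-diene (either ketene acetal geometry) | COC(O[Si](C)(C)C)=C(CC=C(C)C)C(=C)O[Si](C)(C)C | intermediate
14 | (E)-3-[4-(tert-butyldimethylsilyloxy)-3-(3-methylbut-2-enyl)phenyl]-1-[6-methoxy-5-(3-methylbut-2-enyl)-4,6-bis(trimethylsilyloxy)cyclohexa-1,4-dien-1-yl]prop-2-en-1-one (racemic) | COC1(O[Si](C)(C)C)C(CC=C(C)C)=C(O[Si](C)(C)C)CC=C1C(=O)/C=C/c1ccc(O[Si](C)(C)C(C)(C)C)c(CC=C(C)C)c1 | intermediate (not isolated)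
15 | (E)-3-[4-(tert-butyldimethylsilyloxy)-3-(3-methylbut-2-enyl)phenyl]-1-[2,4-dihydroxy-3-(3-methylbut-2-enyl)phenyl]prop-2-en-1-one | CC(C)=CCc1cc(/C=C/C(=O)c2ccc(O)c(CC=C(C)C)c2O)ccc1O[Si](C)(C)C(C)(C)C | intermediate
16 | 4-{(E)-3-[4-(tert-butyldimethylsilyloxy)-3-(3-methylbut-2-enyl)phenyl]prop-2-enoyl}-3-hydroxy-2-[(Z)-3-methylbut-2-enylidene]cyclohexa-3,5-dien-1-one | CC(C)=C/C=C1\C(=O)C=CC(C(=O)/C=C/c2ccc(O[Si](C)(C)C(C)(C)C)c(CC=C(C)C)c2)=C1O | intermediate (not isolated)
17 | (E)-3-[4-(tert-butyldimethylsilyloxy)-3-(3-methylbut-2-enyl)phenyl]-1-(5-hydroxy-2,2-dimethyl-2H-chromen-6-yl)prop-2-en-1-one | CC(C)=CCc1cc(/C=C/C(=O)c2ccc3c(c2O)C=CC(C)(C)O3)ccc1O[Si](C)(C)C(C)(C)C | intermediate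
18 | paratocarpin B, (E)-1-(5-hydroxy-2,2-dimethyl-2H-chromen-6-yl)-3-[4-hydroxy-3-(3-methylbut-2-enyl)phenyl]prop-2-en-1-one | CC(C)=CCc1cc(/C=C/C(=O)c2ccc3c(c2O)C=CC(C)(C)O3)ccc1O | target

## Step count and risks

Total: 10 steps. Longest linear sequence: 7 steps (steps 1, 2, 3, 4, 8, 9, 10); the diene branch (steps 5, 6, 7) joins at step 8.

Least certain steps:

Step 8 (key step). The diene terminus may add to the ynone in a Mukaiyama–Michael fashion and stop at the open-chain stage. Cycloaddition may be diverted to the enone alkene. The moisture-sensitive diene may hydrolyse before it reacts. Aromatization may proceed by loss of silanol instead of methanol, which would leave a methyl ether on O2'. All of these stem from using a larger, cross-conjugated dienophile than the simple acetylenic ketones for which the reaction type is established. The fallback sets out from 13 and 3 and comes back to the route at 18. 13 would be combined with but-3-yn-2-one, the parent dienophile with no competing alkene (toluene, rt; cold dilute HCl), to give 1-[2,4-dihydroxy-3-(3-methylbut-2-enyl)phenyl]ethanone F1. DDQ in benzene would close this to 1-(5-hydroxy-2,2-dimethyl-2H-chromen-6-yl)ethanone F2. Separately 3 would be protected with 3,4-dihydro-2H-pyran and pyridinium p-toluenesulfonate as racemic 3-(3-methylbut-2-enyl)-4-(tetrahydro-2H-pyran-2-yloxy)benzaldehyde F3. Claisen–Schmidt condensation of F2 with F3 (KOH, EtOH/H2O, rt) would give racemic (E)-1-(5-hydroxy-2,2-dimethyl-2H-chromen-6-yl)-3-[3-(3-methylbut-2-enyl)-4-(tetrahydro-2H-pyran-2-yloxy)phenyl]prop-2-en-1-one F4. Pyridinium p-toluenesulfonate in EtOH at 50 °C would then release 18. Ring B is thus attached by aldol condensation after ring A is complete, and is not carried through the cycloaddition.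

Step 1. O-alkylation and double alkylation may outrun ortho C-alkylation, because the phenoxide is ambident and the formyl group lowers the nucleophilicity of the ring carbons. The fallback sets out from 1 and comes back at 3. 1 would be O-alkylated with 3-chloro-3-methylbut-1-yne (DBU, CuCl2 cat., MeCN, 0 °C) to 4-(2-methylbut-3-yn-2-yloxy)benzaldehyde F5. Semi-hydrogenation (H2, Pd/CaCO3 poisoned with Pb(OAc)2, quinoline, EtOAc) would give 4-(2-methylbut-3-en-2-yloxy)benzaldehyde F6. An aromatic Claisen rearrangement (N,N-diethylaniline, 130 °C) would then deliver the prenyl group to the ortho carbon by a [3,3] shift and give 3 after tautomerization.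

Step 4. The N,O-dimethylhydroxylamine set free on quenching may add in conjugate fashion to the new terminal ynone, and the ynone may oligomerize on concentration. Both follow from the high electrophilicity of the β-carbon of an ethynyl ketone. The fallback sets out from 4 and comes back at 9. Wittig olefination of 4 with (triphenylphosphoranylidene)acetaldehyde (toluene, 80 °C) would give (E)-3-[4-(tert-butyldimethylsilyloxy)-3-(3-methylbut-2-enyl)phenyl]prop-2-enal F7. 1,2-Addition of 7 (THF, −78 → 0 °C; aq NH4Cl) would give racemic (E)-1-[4-(tert-butyldimethylsilyloxy)-3-(3-methylbut-2-enyl)phenyl]pent-1-en-4-yn-3-ol F8. Oxidation of this doubly activated carbinol with MnO2 (CH2Cl2, rt) would give 9, and no amine is present at any stage.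

Step 9. Ring closure may take place in part through O2', hydride may be abstracted at the ring B prenyl group, or the chromene may be oxidized further. DDQ discriminates only through the free phenol and the hydrogen bond. The fallback sets out from 9 and comes back at 17. 9 would be combined with the commercial parent diene 1-methoxy-1,3-bis(trimethylsilyloxy)buta-1,3-diene under the conditions of step 8 to give (E)-3-[4-(tert-butyldimethylsilyloxy)-3-(3-methylbut-2-enyl)phenyl]-1-(2,4-dihydroxyphenyl)prop-2-en-1-one F9. The pyran would then be annulated with 3-methylbut-2-enal A3 and ethylenediammonium diacetate (cat., toluene, 100 °C): condensation at C3' between the two oxygens followed by oxa-6π electrocyclization through O4' gives 17 without any oxidant.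

## Further compounds

F1 | step 8 | 1-[2,4-dihydroxy-3-(3-methylbut-2-enyl)phenyl]ethanone | CC(=O)c1ccc(O)c(CC=C(C)C)c1O
F2 | step 8 | 1-(5-hydroxy-2,2-dimethyl-2H-chromen-6-yl)ethanone | CC(=O)c1ccc2c(c1O)C=CC(C)(C)O2
F3 | step 8 | 3-(3-methylbut-2-enyl)-4-(tetrahydro-2H-pyran-2-yloxy)benzaldehyde (racemic) | CC(C)=CCc1cc(C=O)ccc1OC1CCCCO1
F4 | step 8 | (E)-1-(5-hydroxy-2,2-dimethyl-2H-chromen-6-yl)-3-[3-(3-methylbut-2-enyl)-4-(tetrahydro-2H-pyran-2-yloxy)phenyl]prop-2-en-1-one (racemic) | CC(C)=CCc1cc(/C=C/C(=O)c2ccc3c(c2O)C=CC(C)(C)O3)ccc1OC1CCCCO1
F5 | step 1 | 4-(2-methylbut-3-yn-2-yloxy)benzaldehyde | C#CC(C)(C)Oc1ccc(C=O)cc1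
F6 | step 1 | 4-(2-methylbut-3-en-2-yloxy)benzaldehyde | C=CC(C)(C)Oc1ccc(C=O)cc1
F7 | step 4 | (E)-3-[4-(tert-butyldimethylsilyloxy)-3-(3-methylbut-2-enyl)phenyl]prop-2-enal | O=C/C=C/c1ccc(O[Si](C)(C)C(C)(C)C)c(CC=C(C)C)c1
F8 | step 4 | (E)-1-[4-(tert-butyldimethylsilyloxy)-3-(3-methylbut-2-enyl)phenyl]pent-1-en-4-yn-3-ol (racemic) | C#CC(O)/C=C/c1ccc(O[Si](C)(C)C(C)(C)C)c(CC=C(C)C)c1
F9 | step 9 | (E)-3-[4-(tert-butyldimethylsilyloxy)-3-(3-methylbut-2-enyl)phenyl]-1-(2,4-dihydroxyphenyl)prop-2-en-1-one | CC(C)=CCc1cc(/C=C/C(=O)c2ccc(O)cc2O)ccc1O[Si](C)(C)C(C)(C)C
A1 | alternative 1 | 5-(methoxymethoxy)-2,2-dimethyl-2H-chromene | COCOc1cccc2c1C=CC(C)(C)O2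
A2 | alternative 1 | 3-(methoxymethoxy)-2-(trimethylsilyl)phenyl trifluoromethanesulfonate | COCOc1cccc(OS(=O)(=O)C(F)(F)F)c1[Si](C)(C)C
A3 | alternative 1 | 3-methylbut-2-enal | CC(C)=CC=O
A4 | alternative 2 | 6-iodo-5-(methoxymethoxy)-2,2-dimethyl-2H-chromene | COCOc1c(I)ccc2c1C=CC(C)(C)O2
A5 | alternative 2 | carbon monoxide | [C-]#[O+]
A6 | alternative 2 | (E)-2-{2-[4-(tert-butyldimethylsilyloxy)-3-(3-methylbut-2-enyl)phenyl]ethenyl}-4,4,5,5-tetramethyl-1,3,2-dioxaborolane | CC(C)=CCc1cc(/C=C/B2OC(C)(C)C(C)(C)O2)ccc1O[Si](C)(C)C(C)(C)C
A7 | alternative 2 | (E)-3-[4-(tert-butyldimethylsilyloxy)-3-(3-methylbut-2-enyl)phenyl]-1-[5-(methoxymethoxy)-2,2-dimethyl-2H-chromen-6-yl]prop-2-en-1-one, the methoxymethyl tert-butyldimethylsilyl diether of paratocarpin B | CC(C)=CCc1cc(/C=C/C(=O)c2ccc3c(c2OCOC)C=CC(C)(C)O3)ccc1O[Si](C)(C)C(C)(C)C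
A8 | alternative 3 | (E)-1-[2,4-dihydroxy-3-(3-methylbut-2-enyl)phenyl]-3-[4-(methoxymethoxy)-3-(3-methylbut-2-enyl)phenyl]prop-2-en-1-one | CC(C)=CCc1cc(/C=C/C(=O)c2ccc(O)c(CC=C(C)C)c2O)ccc1OCOC
A9 | alternative 3 | (E)-1-(5-hydroxy-2,2-dimethyl-2H-chromen-6-yl)-3-[4-(methoxymethoxy)-3-(3-methylbut-2-enyl)phenyl]prop-2-en-1-one, the ring B methoxymethyl ether of paratocarpin B | CC(C)=CCc1cc(/C=C/C(=O)c2ccc3c(c2O)C=CC(C)(C)O3)ccc1OCOC
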